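I timed the substrate. In these flasks substrate and coupling partner combine to product with the help of the catalyst, and in the gamma run substrate is the limiting reagent, 200 mM against 400 mM of coupling partner.

| flask | substrate | coupling partner | catalyst | time |
|---|---|---|---|---|
| gamma | 200 mM | 400 mM | 16.0 mM |  |
| zeta | 120 mM | 320 mM | 16.0 mM |  |
| delta | 200 mM | 800 mM | 16.0 mM |  |
| theta | 300 mM | 400 mM | 16.0 mM |  |
| epsilon | 100 mM | 400 mM | 32.0 mM | 110 min |

| run | time / min | [product] / mM |
|---|---|---|
| gamma run | 16 | 37.9 |
| gamma run | 31 | 67.6 |
| gamma run | 47 | 92.2 |
| gamma run | 63 | 112.0 |
| gamma run | 79 | 128.5 |
| gamma run | 94 | 138.4 |
| gamma run | 110 | 152.6 |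
| zeta run | 16 | 21.4 |
| zeta run | 31 | 38.6 |
| zeta run | 47 | 52.5 |
| zeta run | 63 | 65.9 |
| zeta run | 79 | 75.7 |
| zeta run | 94 | 81.4 |
| zeta run | 110 | 89.8 |
| delta run | 16 | 46.8 |
| delta run | 31 | 78.2 |
| delta run | 47 | 107.0 |
| delta run | 63 | 126.4 |
| delta run | 79 | 143.1 |
| delta run | 94 | 155.2 |
| delta run | 110 | 165.1 |
| theta run | 16 | 55.5 |
| theta run | 31 | 98.5 |
| theta run | 47 | 135.6 |
| theta run | 63 | 164.5 |
| theta run | 79 | 187.5 |
| theta run | 94 | 206.3 |
| theta run | 110 | 223.1 |

(scatter of a reading: 1 mM)

- how the opening rate goes with [substrate] round the charge of the gamma run: the exponent of the rate at two percent of substrate gone to product (one fixed amount of product, the same in the runs compared)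
- how the opening rate goes with [coupling partner] round the charge of the gamma run: the exponent of the rate at two percent of substrate gone to product
- the zeta run starts with 80.0 mM less of substrate and of coupling partner than the gamma run, and with no product. Compared where both hold the same amount of substrate, once fifteen percent of what the zeta run was charged with has turned into product, is the zeta run faster, slower or alike (within a tenth)?
- product in the epsilon run at 110 min, as a share of the substrate charged

- Overall: substrate + coupling partner -> product, with catalyst as catalyst.
- Constant volume, constant temperature.
- Bound and free are read together.
- An order is taken over about fifteen percent of the charge, up and down.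

From the last reading, the gamma run gave 76.4 min for what I call the substrate time constant: the reading time divided by the natural logarithm of substrate charged over substrate left, as for a first-order element.

I reckoned the same constant for the zeta run, 79.7 min, and for the theta run, 80.8 min, and ranked the runs on that ladder, quickest first. The delta run came first at 63.0 min. It held twice the coupling partner of the gamma run, yet its time constant was shorter by a factor of just 1.21, which I read as an order in coupling partner of about 0.278. The zeta run followed the gamma run at 79.7 min. Its excess of coupling partner over substrate, 200 mM, equals that of the gamma run, so it starts like the gamma run after 80.0 mM of substrate has gone. The question compares rates at equal substrate, which whole-run constants don't give, so I took slopes from the readings instead. The zeta run averaged 1.25 mM/min up to 31 min, with substrate near 101 mM, and the gamma run averaged 1.24 mM/min between 47 min and 63 min, with substrate near 97.9 mM. The ratio of these two readings, 1.01, lies within a tenth of one, so I called the two runs alike. The theta run came last at 80.8 min. It held 1.50 times the substrate of the gamma run with nearly the same constant, so I put the order in substrate near one.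

The catalyst was the open rung, since each earlier run held 16.0 mM. The epsilon run holds twice that. With the gamma constant unchanged, its share at 110 min comes to 76.3%. With the constant divided by two, on the assumption of proportion, the share comes to 94.4%, and that was my reckoning.

The forecast gave 0.95 (0.8 to 1.05), 0.35 (0.2 to 0.5), alike and 94% (85% to 98%), saying “I assume the rate is first order in catalyst, which no run tested”.

The flask gave 1.0 for the order in substrate, 0.24 for the order in coupling partner, alike for the comparison of zeta with gamma, and 85.8% for the epsilon run.

    catalyst + substrate → catalyst-substrate complex (8.040 /M/min)
    catalyst-substrate complex + coupling partner → product + catalyst (11.10 /M/min)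
    substrate + coupling partner → product (0.007500 /M/min)
    2 catalyst ⇌ resting dimer, settled at all times (4180 /M)

Through the same yardstick the epsilon run has a substrate time constant of 56.3 min, so the added catalyst shortened the gamma constant by a factor of 1.36, an exponent of 0.440. The shortfall comes from catalyst tied up as resting dimer: the epsilon run without that step reaches 100% against 85.8%. On the theta run, ln(2) times its constant puts product at half of the charge at 56.0 min, and the flask reaches that point at 54.5 min.

Readings and results are calculated on assumed constants; the scatter is artificial.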